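(All constants come from no measurement; the run is a simulation.)

A closed, stirred vessel holds G, and we must choose the charge of Z.

G 24 mM; time 1.5 h

    G + Z → J + D (k1 = 0.0273 /M/s)
    Z + J ⇌ Z.J, settled at all times (K2 = 77300 /M)
    2 Z → Z2 (k3 = 0.0110 /M/s)
    G + D → G.D (k4 = 0.0235 /M/s)
    Z + D ⇌ Z.D, settled at all times (K5 = 23.6 /M)

1. the equivalents of Z at which the part of the G that has reacted at 1.5 h is just 90%

- percent here means G units held: one G.D counts as two
- what is said of D includes Z.D
- a doubled species enters its step squared and goes two at a time
- the amount of Z is what is sought; it is there from the start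
- run time (flask): 1.5 h

Follow one molecule of G. It can meet free Z or free D, at nearly the same constant, 0.0273 /M/s against 0.0235 /M/s. So we take their mean and treat its loss as pseudo-first-order in the sum of the two:

ln(G charged / G left) = 2.30

mean of c(Z) + c(D) = 2.30 / (0.0254 /M/s × 5400 s) = 16.8 mM

This is the mean free c(Z) + c(D) that G must see over the run.

It looks odd. That mean is less than the 24 mM of G, so the equation G + Z → J + D suggests that one equivalent is ample. But Z doesn't stay. J is half bound at c(Z) = 0.0129 mM, far below the charge of G, so as long as c(Z) stands well above that value, each turn of the first step costs two Z and returns one D. Pairing by itself takes two equivalents of Z, 48.0 mM, to half in 0.263 h, shorter than the run. Our reckoning stops here: it gives the mean, not the charge.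

The forecast says 2.25 equiv, holding that “only about a third of added Z survives as free Z”.

The simulation gives 2.18 equiv, within the margin. G is used 5.8 times as fast by Z as by D at 0.116 h, but that ratio is 0.39 at 1.50 h. At 0.750 h, free Z is 9.99% of its charge, or 5.22 mM, less than the mean 16.8 mM asked of free Z and free D together. With a quarter more Z, the flask reaches 93.6%. The same reckoning puts its mean at 20.1 mM, which is 1.20 times 16.8 mM.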